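The readings were computed with made-up constants; noise was put on by code.

The vessel is closed, stirred and held at 80 °C. In it starting material opens reversibly, partner turns into second intermediate, and the two intermediates couple to product, while second intermediate can also decay to decomposed reagent.

| flask | starting material | partner | temperature | remark | time |
|---|---|---|---|---|---|
| autumn | 0.20 M | 0.95 equiv | 80 °C | the very flask that is asked about, followed so far |  |
| dusk | 0.13 M | 0.95 equiv | 80 °C | run made earlier |  |
| flask | 0.20 M | 0.950 equiv | 80 °C |  | 1.0 h |

| run | time / min | product / % | starting material / % |
|---|---|---|---|
| autumn | 4.00 | 37 | 23 |
| autumn | 8.00 | 47 | 20 |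
| autumn | 15.0 | 44 | 22 |
| autumn | 25.0 | 45 | 21 |
| autumn | 50.0 | 43 | 21 |
| dusk | 2.00 | 18 | 34 |
| dusk | 5.00 | 34 | 27 |
| dusk | 10.0 | 36 | 25 |
| dusk | 15.0 | 39 | 23 |
| dusk | 20.0 | 37 | 24 |

(standard deviation of a reading: 1.5 percentage points)

- product, in percent of the starting material first charged, at 1.0 h
- what to do for the largest gain in product; "none" if nothing gains more than 2 percentage points (amber / grey / red / blue / none)
- product present, with what was taken out counted in, in percent of the starting material first charged, after grey
- product present, with what was taken out counted in, in percent of the starting material first charged, after red

- amber: change nothing and wait 20 min more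
- grey: at 1.0 h add partner, 50.0% of the amount charged, then wait 20 min
- red: at 1.0 h raise the temperature by 15 K, then wait 20 min
- blue: at 1.0 h take out 90% of the product then present, then wait 20 min

- what is taken out of product is counted as made
- steps under discussion: starting material <-> open intermediate; partner -> second intermediate; open intermediate + second intermediate -> product; second intermediate -> decomposed reagent
- the earlier runs do not show what temperature does; that part of a forecast is a guess
- additions bring no volume worth counting

In the autumn flask product stands near 44.8% from 8.00 min on. Starting material holds near 21%, and I read the balance, 34.2%, as open intermediate. So material for coupling remains, and I suspect the partner side has stopped. The dusk flask looks nearly the same, with 0.95 equiv at 80 °C, but it starts at 0.13 M instead of 0.20 M. It levels off lower, near 37.3%.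

I take this as a partition. Decay of second intermediate is first order, but coupling also scales with open intermediate, so dilution favours decay. Let P be product as a fraction of the charge and q the equivalents of partner spent. Open intermediate falls with 1 − P, which gives q = P + ln[1/(1 − P)]/a. The autumn plateau gives a = 1.18, the coupling number: coupling rate over decay rate of second intermediate before any product has formed, a selectivity factor. The dusk plateau reads 0.810. Their ratio, 1.46, read from scattered plateaus, stands near the concentration ratio, 1.54. Grey raises the charge to q = 1.42, and my a then gives 61.8%.

The forecast says 45% now (43.5% to 46%) and chooses grey. It puts grey at 61.5% (57% to 65%), close to mine, and red at 45% (43% to 47.5%), on the ground that “Heating, waiting or removing product does nothing without active partner”.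

The flask gives 44.5% at 1.0 h. The best choice is grey, which reaches 62.0%, a gain of 17 percentage points. Red stays at 44.5%.

    starting material ⇌ open intermediate (K = 1.69, k = 0.0294 /s, Ea = 102 kJ/mol, ΔH = −58.0 kJ/mol)
    partner → second intermediate (k = 0.0181 /s, Ea = 85.0 kJ/mol)
    open intermediate + second intermediate → product (k = 0.0677 /M/s, Ea = 65.0 kJ/mol)
    second intermediate → decomposed reagent (k = 0.00664 /s, Ea = 102 kJ/mol)
    (constants at 80 °C)

Decay of second intermediate is one part of the loss: in the run without that step the autumn flask reaches 93.6% at 1.0 h, against 44.5%. Partner, the limiting reagent, stands at 0% by then. The same step is a part of what grey gains: without it the gain is 6.3 points, against 17 points. Through my a, the product after grey accounts for q = 1.44, beside the 1.42 charged. The neighbour at 0.12 M has a = 0.708 by scaling, and its 34.9% of product accounts for q = 0.955, against 0.950 equiv charged.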